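Atom numbering follows isochroman-1-one: unprimed atoms belong to unit A (the half whose C4 carries the aryl ether), primed atoms to unit B. Compound numbers are those of the steps and of the compound list.

## Analysis of the target

Target 23 is an unsymmetrical dimer of two 7-methoxy-3-methyl-3,4-dihydroisocoumarins. Unit A carries hydroxyls at C6 and C8 and an aryloxy group at C4; unit B carries hydroxyls at C4' and C8', and its O6' is the ether oxygen bound to C4. There are four stereocentres, C3/C4 and C3'/C4', each pair trans on its lactone ring with the configuration (3R,4S); each pair corresponds to an erythro 1-arylpropane-1,2-diol. The two pairs are separated by the aryl ether, so neither can control the other. Sensitive sites are the secondary benzylic aryl ether at C4 (hydrogenolysis, acid ionisation, elimination to the isocoumarin), the free benzylic 4'-hydroxyl next to a lactone (under base it can translactonise to the five-membered phthalide), two chelated phenols and two lactones. The difficulty is threefold: forming the C4–O6' bond at a hindered secondary benzylic carbon with defined configuration, telling O6' from its chelated neighbour O8', and setting the trans relation twice on two rings with the same oxygenation. The strategy rests on one feature of unit A: C1, C8a, C4a and C4 are the four carbons of a hydroxy-ortho-quinodimethane, and O2–C3 is the carbonyl group of acetaldehyde. The ether can therefore be made while C4 is still a primary benzylic carbon, and C3 and C4 are both set when the pyran ring closes.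

## Retrosynthetic reasoning

Target 23 is traced back to its protected form 22, which carries three methoxymethyl ethers (O6, O8, O8') and one silyl ether (O4'). These groups are chosen because acid alone removes them; hydrogenolysis would cut the C4–O6' bond and base would endanger the 4'-hydroxy lactone.

Lactone 22 is taken back to lactol 21 by lowering the oxidation level at C1. This costs one mild oxidation forward and makes the ring accessible by cycloaddition of an aldehyde.

Lactol 21 is cut at C3–C4 and C1–O2 into aldehyde 19 and acetaldehyde 20. The cut is made here because it removes a ring and both stereocentres of unit A at once and turns the hindered secondary ether into the primary benzyl aryl ether of 19. The forward reaction has to generate the dienol of 19 by light, capture it with 20 before it reverts, and control the face and the exo/endo orientation.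

Aldehyde 19 is cut at the CH2–O6' bond, through phenol 18, into benzylic alcohol 5 and the ring B diol 16. A primary benzylic alcohol and a phenol para to a carbonyl-bearing carbon are ideal partners for a redox condensation. The chelated O8' hydroxyl of 16 is less acidic and needs no protection at this stage. The aldehyde of ring A must be masked while the hydroxymethyl group is free, otherwise the two would close to a lactol.

Alcohol 5 goes back through acetal 4 and aldehyde 3 to formyl ester 2 and the commercial benzoate 1. The ester carbon of 1 becomes C4 and the only free ring positions lie between the ester and a hydroxyl, so ortho-formylation places C1 without ambiguity.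

Diol 16 is taken back through benzyl ether 15 to bromo alcohol 14 by cutting C8a'–C1' and C1'–O2', a carbonylative lactonisation. The carboxyl carbon is introduced last because any intermediate with a free benzylic hydroxyl beside an ortho carboxyl group would close to the phthalide. In 14 the benzylic oxygen is silylated and only O3' can cyclise.

Alcohol 14 is derived from bis-silyl ether 13, bromo diol 11 and diol 10. Bromination is unambiguous because the two free ring positions of 10 are equivalent. The bromine then hinders the benzylic hydroxyl, so the two secondary hydroxyls can be told apart by a temporary triethylsilyl group on O3'.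

Diol 10 is traced to diketone 9, N-methoxy-N-methylamide 7, benzyl ether 6 and again 1. Both stereocentres of unit B come from one catalytic reduction of 9, and the two carbons C3' and its methyl group are added to 7 as an acetyl anion equivalent.

## Alternatives that were turned down

Alternative 1: Ring B would be built as an arene by a Diels–Alder reaction between the fully substituted 2-pyrone A2 and the alkynyl ether A3 of the unit A benzylic alcohol. This forms C4a'–C5' and C6'–C7', and loss of carbon dioxide gives benzoate A1. In its favour, the ether oxygen is placed without any phenol differentiation, the polarised alkynyl ether and the ester-bearing pyrone are electronically matched, and the extrusion is irreversible. Against it, A3 is a secondary alkynyl ether with a β-hydrogen, a class that fragments to a ketene on heating, while a tetrasubstituted pyrone needs heat to react. A1 also contains neither lactone, and ring A still lacks C1. All four stereocentres would have to be made beforehand in two separate chains. On regiochemical certainty of the ether this route is as strong as the chosen one. In exchange, the chosen route forms the ether at a primary carbon and obtains ring A with two of its stereocentres in one step, which saves a full asymmetric sequence.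

Alternative 2: The two C8 and C8' hydroxyls would be introduced last, by carbonyl-directed C–H hydroxylation of the dideoxy bis-lactone A5 with [RuCl2(p-cymene)]2 and K2S2O8 to give diacetate A4. In its favour, the aromatic starting materials are simpler, no O8 protecting groups are needed, the only C–H ortho to each lactone carbonyl is the right one, and the reaction type is known. Against it, the medium is strongly acidic and oxidising. A5 contains the ionisable C4 benzylic ether and electron-rich rings, and the product phenols are more oxidisable than the substrate. The step must succeed twice on the complete skeleton, and the acetates must then be removed under conditions that threaten the 4'-hydroxy lactone. This alternative is stronger on step count in the aromatic fragments. The chosen route instead places its uncertain step before the last oxidation-level change and runs it under neutral conditions that the ether tolerates.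

Alternative 3: Both lactones would be closed together by twofold palladium-catalysed alkoxycarbonylation of the bis(aryl bromide) diol A7, giving A6, which is identical with 22. In its favour, the reaction type is reliable (the chosen route uses it once, for ring B) and it leads to the same late intermediate. Against it, A7 already contains the C4–O6' ether at a secondary benzylic carbon. This ether would have to be made by substitution on an open-chain benzylic alcohol, with the risk of ionisation and elimination. Each half also needs its own asymmetric diol synthesis and oxygen differentiation, which roughly doubles the ring B sequence. On precedent this alternative is stronger. The chosen route is shorter by about eight steps and avoids substitution at the secondary centre.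

Key step: step 16

Remark on the chemistry: the sense of induction of the titanium TADDOLate in step 16 cannot be taken from precedent. TADDOL, trans-2,2-dimethyl-α,α,α′,α′-tetraphenyl-1,3-dioxolane-4,5-dimethanol, is to be used as the enantiomer that proves to favour the (3R,4S) adduct.

## Steps

Step 1
Reactants: 1 methyl 3,5-dihydroxy-4-methoxybenzoate
Product: 2 methyl 2-formyl-3,5-dihydroxy-4-methoxybenzoate
Conditions: Cl2CHOMe, TiCl4, CH2Cl2, −10 °C → rt; then H2O
Reagents that add atoms: dichloromethyl methyl ether COC(Cl)Cl; water O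
Why: Rieche formylation. The two free positions are equivalent, each ortho to one hydroxyl and para to the other, and the titanium phenoxide directs ortho. The first formyl group deactivates the ring against a second.

Step 2
Reactants: 2 methyl 2-formyl-3,5-dihydroxy-4-methoxybenzoate
Product: 3 methyl 2-formyl-4-methoxy-3,5-bis(methoxymethoxy)benzoate
Conditions: MOMCl, iPr2NEt, CH2Cl2, 0 → 40 °C
Reagents that add atoms: chloromethyl methyl ether COCCl
Why: Williamson-type O-alkylation of both phenols. The MOM ethers survive hydride, Mitsunobu conditions and light, and the one that becomes O8 later serves as a chelating site.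

Step 3
Reactants: 3 methyl 2-formyl-4-methoxy-3,5-bis(methoxymethoxy)benzoate
Product: 4 methyl 2-(1,3-dioxolan-2-yl)-4-methoxy-3,5-bis(methoxymethoxy)benzoate
Conditions: TMSOCH2CH2OTMS, TMSOTf (cat.), CH2Cl2, −78 → −20 °C; pyridine
Reagents that add atoms: 1,2-bis(trimethylsilyloxy)ethane C[Si](C)(C)OCCO[Si](C)(C)C
Why: Noyori acetalisation under aprotic conditions at low temperature, so the MOM ethers and the ester are untouched. A cyclic acetal is chosen because it does not exchange readily with the neighbouring hydroxymethyl group formed in step 4.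

Step 4
Reactants: 4 methyl 2-(1,3-dioxolan-2-yl)-4-methoxy-3,5-bis(methoxymethoxy)benzoate
Product: 5 [2-(1,3-dioxolan-2-yl)-4-methoxy-3,5-bis(methoxymethoxy)phenyl]methanol
Conditions: LiAlH4, THF, 0 °C; basic work-up
Reagents that add atoms: none
Why: Hydride reduction of the ester to the primary benzylic alcohol. Acetal and MOM ethers are inert to LiAlH4.

Step 5
Reactants: 1 methyl 3,5-dihydroxy-4-methoxybenzoate
Product: 6 methyl 3,5-bis(benzyloxy)-4-methoxybenzoate
Conditions: BnBr, K2CO3, DMF, rt → 50 °C
Reagents that add atoms: benzyl bromide BrCc1ccccc1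
Why: Williamson ether synthesis. Benzyl ethers are used on ring B because they survive organolithium, formic acid, bromination and carbonylation, and are removed under neutral conditions before the fragment coupling.

Step 6
Reactants: 6 methyl 3,5-bis(benzyloxy)-4-methoxybenzoate
Product: 7 3,5-bis(benzyloxy)-N,4-dimethoxy-N-methylbenzamide
Conditions: MeNH(OMe)·HCl, iPrMgCl, THF, −20 → 0 °C
Reagents that add atoms: N,O-dimethylhydroxylamine hydrochloride CNOC.Cl
Why: Aminolysis of the ester by the magnesium amide gives the N-methoxy-N-methylamide (Weinreb amide).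

Step 7
Reactants: 7 3,5-bis(benzyloxy)-N,4-dimethoxy-N-methylbenzamide
Product: 9 1-[3,5-bis(benzyloxy)-4-methoxyphenyl]propane-1,2-dione, via 2-ethoxy enone 8 (not isolated)
Conditions: CH2=CHOEt, tBuLi, THF, −78 → 0 °C; 7, −78 °C; then 1 M HCl, rt
Reagents that add atoms: ethyl vinyl ether C=COCC; water O
Why: 1-Ethoxyvinyllithium is an acetyl anion equivalent. The chelated tetrahedral adduct of the Weinreb amide prevents a second addition, and acid hydrolysis of the enol ether reveals the second carbonyl.

Step 8
Reactants: 9 1-[3,5-bis(benzyloxy)-4-methoxyphenyl]propane-1,2-dione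
Product: 10 (1S,2R)-1-[3,5-bis(benzyloxy)-4-methoxyphenyl]propane-1,2-diol
Conditions: RuCl[(R,R)-TsDPEN](p-cymene) (1 mol%), HCO2H/Et3N (5:2), 40 °C
Reagents that add atoms: none
Why: Noyori-type asymmetric transfer hydrogenation of a 1-aryl-1,2-dione. The first reduction gives a configurationally labile ketol, and the second is catalyst-controlled with dynamic kinetic resolution, which gives the anti (erythro) diol. The (R,R)-catalyst sets the benzylic carbon as S in the usual aryl ketone sense, and C2 follows as R.

Step 9
Reactants: 10 (1S,2R)-1-[3,5-bis(benzyloxy)-4-methoxyphenyl]propane-1,2-diol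
Product: 11 (1S,2R)-1-[3,5-bis(benzyloxy)-2-bromo-4-methoxyphenyl]propane-1,2-diol
Conditions: NBS (1.0 equiv), MeCN, 0 °C
Reagents that add atoms: N-bromosuccinimide BrN1C(=O)CCC1=O
Why: Electrophilic aromatic bromination. The two free positions are equivalent, each ortho to one benzyloxy group and para to the other, and the benzyl rings are not activated.

Step 10
Reactants: 11 (1S,2R)-1-[3,5-bis(benzyloxy)-2-bromo-4-methoxyphenyl]propane-1,2-diol
Product: 13 tert-butyl{[(1S,2R)-1-[3,5-bis(benzyloxy)-2-bromo-4-methoxyphenyl]-2-(triethylsilyloxy)propyl]oxy}dimethylsilane, via C2 triethylsilyl ether 12 (not isolated)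
Conditions: TESCl, imidazole, CH2Cl2, −30 °C; then 2,6-lutidine, TBSOTf, −30 → 0 °C
Reagents that add atoms: chlorotriethylsilane CC[Si](Cl)(CC)CC; tert-butyldimethylsilyl triflate CC(C)(C)[Si](C)(C)OS(=O)(=O)C(F)(F)F
Why: Sterically controlled silylation. The benzylic hydroxyl lies next to the ortho-bromo arene and is the slower one, so the small chlorosilane takes the methyl carbinol, and the reactive triflate then silylates the benzylic oxygen.

Step 11
Reactants: 13 tert-butyl{[(1S,2R)-1-[3,5-bis(benzyloxy)-2-bromo-4-methoxyphenyl]-2-(triethylsilyloxy)propyl]oxy}dimethylsilane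
Product: 14 (1S,2R)-1-[3,5-bis(benzyloxy)-2-bromo-4-methoxyphenyl]-1-(tert-butyldimethylsilyloxy)propan-2-ol
Conditions: PPTS, MeOH, 0 °C → rt
Reagents that add atoms: none
Why: Acid-catalysed solvolysis removes the triethylsilyl ether much faster than the hindered benzylic tert-butyldimethylsilyl ether. Acidic conditions avoid base-induced silyl migration.

Step 12
Reactants: 14 (1S,2R)-1-[3,5-bis(benzyloxy)-2-bromo-4-methoxyphenyl]-1-(tert-butyldimethylsilyloxy)propan-2-ol
Product: 15 (3R,4S)-6,8-bis(benzyloxy)-4-(tert-butyldimethylsilyloxy)-7-methoxy-3-methylisochroman-1-one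
Conditions: Pd(OAc)2 (5 mol%), Xantphos (6 mol%), CO (1 atm), Et3N, toluene, 90 °C
Reagents that add atoms: carbon monoxide [C-]#[O+]
Why: Palladium-catalysed carbonylative lactonisation (intramolecular alkoxycarbonylation of an aryl bromide). Only the C2 hydroxyl is free, so the acyl palladium intermediate can close only the six-membered lactone, and neither stereocentre is touched.

Step 13
Reactants: 15 (3R,4S)-6,8-bis(benzyloxy)-4-(tert-butyldimethylsilyloxy)-7-methoxy-3-methylisochroman-1-one
Product: 16 (3R,4S)-4-(tert-butyldimethylsilyloxy)-6,8-dihydroxy-7-methoxy-3-methylisochroman-1-one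
Conditions: H2 (1 atm), 10% Pd/C, EtOAc, rt
Reagents that add atoms: none
Why: Hydrogenolysis of the two aryl benzyl ethers under neutral conditions. The benzylic silyl ether on the electron-poor lactone ring and the lactone itself are not cleaved.

Step 14
Reactants: 5 [2-(1,3-dioxolan-2-yl)-4-methoxy-3,5-bis(methoxymethoxy)phenyl]methanol; 16 (3R,4S)-4-(tert-butyldimethylsilyloxy)-6,8-dihydroxy-7-methoxy-3-methylisochroman-1-one
Product: 18 6-({[(3R,4S)-4-(tert-butyldimethylsilyloxy)-8-hydroxy-7-methoxy-3-methyl-1-oxoisochroman-6-yl]oxy}methyl)-3-methoxy-2,4-bis(methoxymethoxy)benzaldehyde, via dioxolane ether 17 (not isolated)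
Conditions: PPh3, DIAD, THF, 0 °C → rt; then 0.5 M aq. HCl, 0 °C → rt
Reagents that add atoms: water O
Why: Mitsunobu etherification of a primary benzylic alcohol. The 6-hydroxyl, para to the carbonyl-bearing carbon, is the acidic and unhindered phenol, whereas the 8-hydroxyl is held in a hydrogen bond to the lactone carbonyl. Dilute acid then hydrolyses the dioxolane of the electron-rich benzaldehyde faster than aryl MOM or silyl ethers.

Step 15
Reactants: 18 6-({[(3R,4S)-4-(tert-butyldimethylsilyloxy)-8-hydroxy-7-methoxy-3-methyl-1-oxoisochroman-6-yl]oxy}methyl)-3-methoxy-2,4-bis(methoxymethoxy)benzaldehyde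
Product: 19 6-({[(3R,4S)-4-(tert-butyldimethylsilyloxy)-7-methoxy-8-(methoxymethoxy)-3-methyl-1-oxoisochroman-6-yl]oxy}methyl)-3-methoxy-2,4-bis(methoxymethoxy)benzaldehyde
Conditions: MOMCl, iPr2NEt, nBu4NI (cat.), CH2Cl2, 0 → 40 °C
Reagents that add atoms: chloromethyl methyl ether COCCl
Why: O-Alkylation of the remaining chelated phenol. No free phenol then competes for titanium or acts as a hydrogen donor in the photochemical step.

Step 16
Reactants: 19 6-({[(3R,4S)-4-(tert-butyldimethylsilyloxy)-7-methoxy-8-(methoxymethoxy)-3-methyl-1-oxoisochroman-6-yl]oxy}methyl)-3-methoxy-2,4-bis(methoxymethoxy)benzaldehyde; 20 acetaldehyde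
Product: 21 (3R,4S)-4-{[(3R,4S)-4-(tert-butyldimethylsilyloxy)-7-methoxy-8-(methoxymethoxy)-3-methyl-1-oxoisochroman-6-yl]oxy}-7-methoxy-6,8-bis(methoxymethoxy)-3-methylisochroman-1-ol (both C1 epimers)
Conditions: Ti(OiPr)4 (2 equiv), TADDOL (2.2 equiv, whichever enantiomer leads to 21), toluene, rt; then 19, MeCHO (20 equiv), hν (365 nm LED), −20 °C; aq. potassium sodium tartrate
Reagents that add atoms: none
Why: Proposed new method: Excitation of the aryl aldehyde at 365 nm, intersystem crossing and 1,5-hydrogen transfer from the benzylic, oxygen-substituted CH2 group give the long-lived E-hydroxy-ortho-quinodimethane with the aryloxy group outside, which the titanium TADDOLate holds as a titanium dienolate. Acetaldehyde bound to titanium is attacked at carbon by C4, the vinylogous enolate terminus, and its oxygen closes onto C1. The pyran ring is thus closed by an oxa-[4+2] cycloaddition or, in the stepwise limit, by vinylogous aldol addition followed by 6-exo-trig hemiacetal formation, and both paths give 21 with rearomatisation as driving force. The closest known reaction type is the titanium-mediated photoenolisation/Diels–Alder reaction of 2-alkylbenzaldehydes with enones, including TADDOL-controlled versions, together with thermal hetero-Diels–Alder reactions of ortho-quinodimethanes with aldehydes; new here is an unactivated aliphatic aldehyde as the 2π partner of a photoenol. The configuration at C4 depends on which face of the planar dienol is attacked and is controlled by the chiral diolate on titanium, because the stereocentres of ring B are too remote to intervene. The trans relation at C3 needs the methyl group exo: in the working model titanium is held between the dienol oxygen and the C8 MOM ether on the arene side of the forming ring and binds the aldehyde lone pair anti to methyl, which places H over the ring and CH3 outside. The step needs C–C bond formation at C4 with C–O bond formation at C1, secured by the oxygen donor at C1 and the titanium tether, and hydrogen transfer from the benzylic CH2 and not from a MOM group, secured by the six-membered transition state and the weaker benzylic C–H bond; O8 is an ether, so no excited-state proton transfer competes. C1 is formed as a mixture of epimers, which does not matter because it is oxidised next, and an adduct from the wrong face would be a diastereomer that can be separated from 21.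

Step 17
Reactants: 21 (3R,4S)-4-{[(3R,4S)-4-(tert-butyldimethylsilyloxy)-7-methoxy-8-(methoxymethoxy)-3-methyl-1-oxoisochroman-6-yl]oxy}-7-methoxy-6,8-bis(methoxymethoxy)-3-methylisochroman-1-ol
Product: 22 (3R,4S)-4-{[(3R,4S)-4-(tert-butyldimethylsilyloxy)-7-methoxy-8-(methoxymethoxy)-3-methyl-1-oxoisochroman-6-yl]oxy}-7-methoxy-6,8-bis(methoxymethoxy)-3-methylisochroman-1-one
Conditions: nBu4N[RuO4] (5 mol%), NMO, 4 Å MS, CH2Cl2, rt
Reagents that add atoms: none
Why: Ley–Griffith oxidation of a lactol to the lactone under neutral conditions. Both C1 epimers converge and C3 and C4 are not affected.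

Step 18
Reactants: 22 (3R,4S)-4-{[(3R,4S)-4-(tert-butyldimethylsilyloxy)-7-methoxy-8-(methoxymethoxy)-3-methyl-1-oxoisochroman-6-yl]oxy}-7-methoxy-6,8-bis(methoxymethoxy)-3-methylisochroman-1-one
Product: 23 (3R,4S)-4-{[(3R,4S)-4,8-dihydroxy-7-methoxy-3-methyl-1-oxoisochroman-6-yl]oxy}-6,8-dihydroxy-7-methoxy-3-methylisochroman-1-one
Conditions: HCl (1.25 M in MeOH), THF, 0 °C → rt
Reagents that add atoms: none
Why: Acid-catalysed methanolysis removes the three aryl MOM ethers as dimethoxymethane and the silyl ether as its methyl ether. The C4 benzylic ether should survive because ionisation at C4 is disfavoured by the ortho lactone carbonyl.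

## Compound list

1 | methyl 3,5-dihydroxy-4-methoxybenzoate | COC(=O)c1cc(O)c(OC)c(O)c1 | starting material
2 | methyl 2-formyl-3,5-dihydroxy-4-methoxybenzoate | COC(=O)c1cc(O)c(OC)c(O)c1C=O | intermediate
3 | methyl 2-formyl-4-methoxy-3,5-bis(methoxymethoxy)benzoate | COC(=O)c1cc(OCOC)c(OC)c(OCOC)c1C=O | intermediate
4 | methyl 2-(1,3-dioxolan-2-yl)-4-methoxy-3,5-bis(methoxymethoxy)benzoate | COC(=O)c1cc(OCOC)c(OC)c(OCOC)c1C1OCCO1 | intermediate
5 | [2-(1,3-dioxolan-2-yl)-4-methoxy-3,5-bis(methoxymethoxy)phenyl]methanol | OCc1cc(OCOC)c(OC)c(OCOC)c1C1OCCO1 | intermediate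
6 | methyl 3,5-bis(benzyloxy)-4-methoxybenzoate | COC(=O)c1cc(OCc2ccccc2)c(OC)c(OCc2ccccc2)c1 | intermediate
7 | 3,5-bis(benzyloxy)-N,4-dimethoxy-N-methylbenzamide | CON(C)C(=O)c1cc(OCc2ccccc2)c(OC)c(OCc2ccccc2)c1 | intermediate
8 | 1-[3,5-bis(benzyloxy)-4-methoxyphenyl]-2-ethoxyprop-2-en-1-one | CCOC(=C)C(=O)c1cc(OCc2ccccc2)c(OC)c(OCc2ccccc2)c1 | intermediate
9 | 1-[3,5-bis(benzyloxy)-4-methoxyphenyl]propane-1,2-dione | CC(=O)C(=O)c1cc(OCc2ccccc2)c(OC)c(OCc2ccccc2)c1 | intermediate
10 | (1S,2R)-1-[3,5-bis(benzyloxy)-4-methoxyphenyl]propane-1,2-diol | C[C@@H](O)[C@@H](O)c1cc(OCc2ccccc2)c(OC)c(OCc2ccccc2)c1 | intermediate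
11 | (1S,2R)-1-[3,5-bis(benzyloxy)-2-bromo-4-methoxyphenyl]propane-1,2-diol | C[C@@H](O)[C@@H](O)c1cc(OCc2ccccc2)c(OC)c(OCc2ccccc2)c1Br | intermediate
12 | (1S,2R)-1-[3,5-bis(benzyloxy)-2-bromo-4-methoxyphenyl]-2-(triethylsilyloxy)propan-1-ol | C[C@@H](O[Si](CC)(CC)CC)[C@@H](O)c1cc(OCc2ccccc2)c(OC)c(OCc2ccccc2)c1Br | intermediate
13 | tert-butyl{[(1S,2R)-1-[3,5-bis(benzyloxy)-2-bromo-4-methoxyphenyl]-2-(triethylsilyloxy)propyl]oxy}dimethylsilane | C[C@@H](O[Si](CC)(CC)CC)[C@@H](O[Si](C)(C)C(C)(C)C)c1cc(OCc2ccccc2)c(OC)c(OCc2ccccc2)c1Br | intermediate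
14 | (1S,2R)-1-[3,5-bis(benzyloxy)-2-bromo-4-methoxyphenyl]-1-(tert-butyldimethylsilyloxy)propan-2-ol | C[C@@H](O)[C@@H](O[Si](C)(C)C(C)(C)C)c1cc(OCc2ccccc2)c(OC)c(OCc2ccccc2)c1Br | intermediate
15 | (3R,4S)-6,8-bis(benzyloxy)-4-(tert-butyldimethylsilyloxy)-7-methoxy-3-methylisochroman-1-one | COc1c(OCc3ccccc3)cc2c(c1OCc1ccccc1)C(=O)O[C@H](C)[C@H]2O[Si](C)(C)C(C)(C)C | intermediate
16 | (3R,4S)-4-(tert-butyldimethylsilyloxy)-6,8-dihydroxy-7-methoxy-3-methylisochroman-1-one | COc1c(O)cc2c(c1O)C(=O)O[C@H](C)[C@H]2O[Si](C)(C)C(C)(C)C | intermediate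
17 | (3R,4S)-4-(tert-butyldimethylsilyloxy)-6-{[2-(1,3-dioxolan-2-yl)-4-methoxy-3,5-bis(methoxymethoxy)phenyl]methoxy}-8-hydroxy-7-methoxy-3-methylisochroman-1-one | C1(OCCO1)c1c(OCOC)c(OC)c(OCOC)cc1COc1cc2c(c(O)c1OC)C(=O)O[C@H](C)[C@H]2O[Si](C)(C)C(C)(C)C | intermediate
18 | 6-({[(3R,4S)-4-(tert-butyldimethylsilyloxy)-8-hydroxy-7-methoxy-3-methyl-1-oxoisochroman-6-yl]oxy}methyl)-3-methoxy-2,4-bis(methoxymethoxy)benzaldehyde | O=Cc1c(OCOC)c(OC)c(OCOC)cc1COc1cc2c(c(O)c1OC)C(=O)O[C@H](C)[C@H]2O[Si](C)(C)C(C)(C)C | intermediate
19 | 6-({[(3R,4S)-4-(tert-butyldimethylsilyloxy)-7-methoxy-8-(methoxymethoxy)-3-methyl-1-oxoisochroman-6-yl]oxy}methyl)-3-methoxy-2,4-bis(methoxymethoxy)benzaldehyde | O=Cc1c(OCOC)c(OC)c(OCOC)cc1COc1cc2c(c(OCOC)c1OC)C(=O)O[C@H](C)[C@H]2O[Si](C)(C)C(C)(C)C | intermediate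
20 | acetaldehyde | CC=O | starting material
21 | (3R,4S)-4-{[(3R,4S)-4-(tert-butyldimethylsilyloxy)-7-methoxy-8-(methoxymethoxy)-3-methyl-1-oxoisochroman-6-yl]oxy}-7-methoxy-6,8-bis(methoxymethoxy)-3-methylisochroman-1-ol | COc1c(OCOC)cc2c(c1OCOC)C(O)O[C@H](C)[C@H]2Oc1cc2c(c(OCOC)c1OC)C(=O)O[C@H](C)[C@H]2O[Si](C)(C)C(C)(C)C | intermediate
22 | (3R,4S)-4-{[(3R,4S)-4-(tert-butyldimethylsilyloxy)-7-methoxy-8-(methoxymethoxy)-3-methyl-1-oxoisochroman-6-yl]oxy}-7-methoxy-6,8-bis(methoxymethoxy)-3-methylisochroman-1-one | COc1c(OCOC)cc2c(c1OCOC)C(=O)O[C@H](C)[C@H]2Oc1cc2c(c(OCOC)c1OC)C(=O)O[C@H](C)[C@H]2O[Si](C)(C)C(C)(C)C | intermediate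
23 | (3R,4S)-4-{[(3R,4S)-4,8-dihydroxy-7-methoxy-3-methyl-1-oxoisochroman-6-yl]oxy}-6,8-dihydroxy-7-methoxy-3-methylisochroman-1-one | COc1c(O)cc2c(c1O)C(=O)O[C@H](C)[C@H]2Oc1cc2c(c(O)c1OC)C(=O)O[C@H](C)[C@H]2O | target

## Step count and least certain steps

Total: 18 steps. Longest linear sequence: 14 steps (steps 5 to 18, from 1 through ring B to 23). The ring A alcohol 5 is made in 4 steps and joins at step 14.

**Step 16 (key step, Proposed new method).** The dienol may return to 19 faster than acetaldehyde captures it, because a simple aliphatic aldehyde is a weak 2π partner. Facial or exo/endo control may be poor. Titanium alkoxide may condense acetaldehyde with itself, and hydrogen abstraction from a MOM methylene may compete. The fallback uses known chemistry and forms the C4–O6' bond by Mitsunobu inversion on a ring A lactone made from 16: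
- 16 is converted with MOMCl and iPr2NEt into (3R,4S)-4-(tert-butyldimethylsilyloxy)-7-methoxy-6,8-bis(methoxymethoxy)-3-methylisochroman-1-one F1.
- HF·pyridine frees the trans alcohol (3R,4S)-4-hydroxy-7-methoxy-6,8-bis(methoxymethoxy)-3-methylisochroman-1-one F2.
- A Mitsunobu reaction with chloroacetic acid inverts C4 to the cis ester (3R,4R)-7-methoxy-6,8-bis(methoxymethoxy)-3-methyl-1-oxoisochroman-4-yl chloroacetate F3.
- Thiourea with NaHCO3 removes the chloroacetyl group without opening the lactone and gives the cis alcohol (3R,4R)-4-hydroxy-7-methoxy-6,8-bis(methoxymethoxy)-3-methylisochroman-1-one F4.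
- A second Mitsunobu reaction, with the 6-hydroxyl of a second portion of 16 as nucleophile, inverts C4 again and gives (3R,4S)-4-{[(3R,4S)-4-(tert-butyldimethylsilyloxy)-8-hydroxy-7-methoxy-3-methyl-1-oxoisochroman-6-yl]oxy}-7-methoxy-6,8-bis(methoxymethoxy)-3-methylisochroman-1-one F5.
- MOMCl and iPr2NEt convert F5 into 22, where the route is rejoined.

**Step 8.** Over-reduction is not the concern; incomplete dynamic resolution of the ketol is, which would lower the anti selectivity or the enantiomeric purity on this electron-rich aryl dione. The fallback sets the two centres one after the other: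
- 7 reacts with EtMgBr to give 1-[3,5-bis(benzyloxy)-4-methoxyphenyl]propan-1-one F6.
- Its sodium enolate (NaN(SiMe3)2) is hydroxylated with the enantiomer of (camphorsulfonyl)oxaziridine that delivers (2R)-1-[3,5-bis(benzyloxy)-4-methoxyphenyl]-2-hydroxypropan-1-one F7.
- Chelation-controlled reduction of F7 with Zn(BH4)2 gives the anti diol 10.

**Step 10.** Discrimination between the two secondary hydroxyls may be incomplete, or the silyl groups may scramble; either would lead to the isomeric phthalide after carbonylation. The fallback lets an enzyme choose the oxygen: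
- Candida antarctica lipase B with vinyl acetate acylates only the methyl carbinol of 11 and gives (1S,2R)-1-[3,5-bis(benzyloxy)-2-bromo-4-methoxyphenyl]-1-hydroxypropan-2-yl acetate F8.
- TBSOTf and 2,6-lutidine give (1S,2R)-1-[3,5-bis(benzyloxy)-2-bromo-4-methoxyphenyl]-1-(tert-butyldimethylsilyloxy)propan-2-yl acetate F9.
- iBu2AlH at −78 °C removes the acetate reductively and gives 14.

**Step 12.** Oxidative addition at the doubly ortho-substituted aryl bromide may be slow, and prolonged heating with base may move the silyl group to the neighbouring oxygen. The fallback replaces catalysis by halogen–metal exchange: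
- 14 is deprotonated with MeMgBr, treated with tBuLi at −78 °C and quenched with CO2 to give 2-[(1S,2R)-1-(tert-butyldimethylsilyloxy)-2-hydroxypropyl]-4,6-bis(benzyloxy)-5-methoxybenzoic acid F10.
- Dehydrative lactonisation of F10 with EDC·HCl and DMAP gives 15.

**Step 18.** Acid may ionise the C4 benzylic ether or equilibrate the 4'-hydroxy lactone of ring B with its phthalide isomer before all MOM groups are gone. The fallback avoids protic acid:
- HF·pyridine converts 22 into (3R,4S)-4-{[(3R,4S)-4-hydroxy-7-methoxy-8-(methoxymethoxy)-3-methyl-1-oxoisochroman-6-yl]oxy}-7-methoxy-6,8-bis(methoxymethoxy)-3-methylisochroman-1-one F11.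
- The three aryl MOM ethers of F11 are then cleaved with TMSOTf and 2,2′-bipyridyl in CH2Cl2 followed by water, which gives 23.

## Further compounds

F1 | step 16 | (3R,4S)-4-(tert-butyldimethylsilyloxy)-7-methoxy-6,8-bis(methoxymethoxy)-3-methylisochroman-1-one | COc1c(OCOC)cc2c(c1OCOC)C(=O)O[C@H](C)[C@H]2O[Si](C)(C)C(C)(C)C
F2 | step 16 | (3R,4S)-4-hydroxy-7-methoxy-6,8-bis(methoxymethoxy)-3-methylisochroman-1-one | COc1c(OCOC)cc2c(c1OCOC)C(=O)O[C@H](C)[C@H]2O
F3 | step 16 | (3R,4R)-7-methoxy-6,8-bis(methoxymethoxy)-3-methyl-1-oxoisochroman-4-yl chloroacetate | COc1c(OCOC)cc2c(c1OCOC)C(=O)O[C@H](C)[C@@H]2OC(=O)CCl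
F4 | step 16 | (3R,4R)-4-hydroxy-7-methoxy-6,8-bis(methoxymethoxy)-3-methylisochroman-1-one | COc1c(OCOC)cc2c(c1OCOC)C(=O)O[C@H](C)[C@@H]2O
F5 | step 16 | (3R,4S)-4-{[(3R,4S)-4-(tert-butyldimethylsilyloxy)-8-hydroxy-7-methoxy-3-methyl-1-oxoisochroman-6-yl]oxy}-7-methoxy-6,8-bis(methoxymethoxy)-3-methylisochroman-1-one | COc1c(OCOC)cc2c(c1OCOC)C(=O)O[C@H](C)[C@H]2Oc1cc2c(c(O)c1OC)C(=O)O[C@H](C)[C@H]2O[Si](C)(C)C(C)(C)C
F6 | step 8 | 1-[3,5-bis(benzyloxy)-4-methoxyphenyl]propan-1-one | CCC(=O)c1cc(OCc2ccccc2)c(OC)c(OCc2ccccc2)c1
F7 | step 8 | (2R)-1-[3,5-bis(benzyloxy)-4-methoxyphenyl]-2-hydroxypropan-1-one | C[C@@H](O)C(=O)c1cc(OCc2ccccc2)c(OC)c(OCc2ccccc2)c1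
F8 | step 10 | (1S,2R)-1-[3,5-bis(benzyloxy)-2-bromo-4-methoxyphenyl]-1-hydroxypropan-2-yl acetate | C[C@@H](OC(C)=O)[C@@H](O)c1cc(OCc2ccccc2)c(OC)c(OCc2ccccc2)c1Br
F9 | step 10 | (1S,2R)-1-[3,5-bis(benzyloxy)-2-bromo-4-methoxyphenyl]-1-(tert-butyldimethylsilyloxy)propan-2-yl acetate | C[C@@H](OC(C)=O)[C@@H](O[Si](C)(C)C(C)(C)C)c1cc(OCc2ccccc2)c(OC)c(OCc2ccccc2)c1Br
F10 | step 12 | 2-[(1S,2R)-1-(tert-butyldimethylsilyloxy)-2-hydroxypropyl]-4,6-bis(benzyloxy)-5-methoxybenzoic acid | C[C@@H](O)[C@@H](O[Si](C)(C)C(C)(C)C)c1cc(OCc2ccccc2)c(OC)c(OCc2ccccc2)c1C(O)=O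
F11 | step 18 | (3R,4S)-4-{[(3R,4S)-4-hydroxy-7-methoxy-8-(methoxymethoxy)-3-methyl-1-oxoisochroman-6-yl]oxy}-7-methoxy-6,8-bis(methoxymethoxy)-3-methylisochroman-1-one | COc1c(OCOC)cc2c(c1OCOC)C(=O)O[C@H](C)[C@H]2Oc1cc2c(c(OCOC)c1OC)C(=O)O[C@H](C)[C@H]2O
A1 | alternative 1 | methyl 6-[(1S,2R)-1-(tert-butyldimethylsilyloxy)-2-(methoxymethoxy)propyl]-4-{(1S,2R)-1-[4-methoxy-3,5-bis(methoxymethoxy)phenyl]-2-(methoxymethoxy)propoxy}-3-methoxy-2-(methoxymethoxy)benzoate | COC(=O)c1c(OCOC)c(OC)c(O[C@@H](c2cc(OCOC)c(OC)c(OCOC)c2)[C@@H](C)OCOC)cc1[C@H](O[Si](C)(C)C(C)(C)C)[C@@H](C)OCOC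
A2 | alternative 1 | methyl 6-[(1R,2R)-1-(tert-butyldimethylsilyloxy)-2-(methoxymethoxy)propyl]-3-methoxy-4-(methoxymethoxy)-2-oxo-2H-pyran-5-carboxylate | COC(=O)c1c(OCOC)c(OC)c(=O)oc1[C@H](O[Si](C)(C)C(C)(C)C)[C@@H](C)OCOC
A3 | alternative 1 | 5-[(1S,2R)-1-(ethynyloxy)-2-(methoxymethoxy)propyl]-2-methoxy-1,3-bis(methoxymethoxy)benzene | C#CO[C@@H](c1cc(OCOC)c(OC)c(OCOC)c1)[C@@H](C)OCOC
A4 | alternative 2 | 6,4'-di-O-acetyl derivative of 23 | COc1c(OC(C)=O)cc2c(c1O)C(=O)O[C@H](C)[C@H]2Oc1cc2c(c(O)c1OC)C(=O)O[C@H](C)[C@H]2OC(C)=O
A5 | alternative 2 | 8,8'-dideoxy-6,4'-di-O-acetyl derivative of 23 | COc1c(OC(C)=O)cc2c(c1)C(=O)O[C@H](C)[C@H]2Oc1cc2c(cc1OC)C(=O)O[C@H](C)[C@H]2OC(C)=O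
A6 | alternative 3 | 6,8,8'-tri-O-methoxymethyl-4'-O-tert-butyldimethylsilyl derivative of 23 (identical with 22) | COc1c(OCOC)cc2c(c1OCOC)C(=O)O[C@H](C)[C@H]2Oc1cc2c(c(OCOC)c1OC)C(=O)O[C@H](C)[C@H]2O[Si](C)(C)C(C)(C)C
A7 | alternative 3 | (1S,2R)-1-[2-bromo-4-methoxy-3,5-bis(methoxymethoxy)phenyl]-1-{4-bromo-5-[(1S,2R)-1-(tert-butyldimethylsilyloxy)-2-hydroxypropyl]-2-methoxy-3-(methoxymethoxy)phenoxy}propan-2-ol | C[C@@H](O)[C@@H](Oc1cc([C@H](O[Si](C)(C)C(C)(C)C)[C@@H](C)O)c(Br)c(OCOC)c1OC)c1cc(OCOC)c(OC)c(OCOC)c1Br
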